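## Retrosynthetic overview

1. The target is 5-[(8Z,11Z,16S)-16-hydroxyheptadeca-8,11-dien-1-yl]benzene-1,3-diol. Its only ring, the arene, is bought as 5-bromoresorcinol, so no ring is formed at any stage.
2. Key disconnection: both Z-alkenes (C8=C9 and C11=C12) are cut in one operation. This gives a propane-1,3-diyl bis-ylide linchpin (C9–C11) and two aldehydes, joined by a one-pot three-component sequential double Wittig instead of the usual skipped-diyne/semi-hydrogenation or stepwise Wittig plan.
3. Aryl aldehyde (arene + C1–C8): sp2–sp3 Kumada–Corriu coupling of bis-MOM 5-bromoresorcinol with a non-8-enyl Grignard, then oxidative cleavage of the terminal alkene.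
4. Chiral aldehyde (C12–C17): (S)-propylene oxide opened at CH2 by a butenyl Grignard (stereocentre bought, never touched), then silylation and ozonolysis.
5. End game: one acidic methanolysis removes both MOM groups and the TBS ether.

Assumption: reagents that deliver only a protecting group or an oxygen atom (MOMCl, TBSCl, NaIO4, O3) are listed under "Reagents that add atoms" and not numbered; but-3-en-1-ylmagnesium bromide is taken as its commercial THF solution.

## Route

Step 1
Reactants: 1 5-bromobenzene-1,3-diol (5-bromoresorcinol)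
Product: 2 1-bromo-3,5-bis(methoxymethoxy)benzene
Conditions: MOMCl (2.5 equiv), iPr2NEt (3 equiv), CH2Cl2, 0 °C → rt
Reagents that add atoms: chloromethyl methyl ether (MOMCl), COCCl
Why: Double O-alkylation of the phenols by the reactive α-chloro ether (MOM protection, Williamson-type) gives acetals that survive Grignard, ylide and oxidative conditions and leave with mild acid at the end.

Step 2
Reactants: 2 1-bromo-3,5-bis(methoxymethoxy)benzene; 3 9-bromonon-1-ene
Product: 5 1,3-bis(methoxymethoxy)-5-(non-8-en-1-yl)benzene, via non-8-enylmagnesium bromide 4 (not isolated)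
Conditions: 3, Mg, THF, rt → 40 °C; then 2, PdCl2(dppf) (3 mol %), THF, 0 → 50 °C
Reagents that add atoms: none
Why: Kumada–Corriu cross-coupling, in which zerovalent palladium inserts into the aryl bromide, the primary alkyl Grignard 4 transmetalates, and the wide-bite-angle dppf ligand makes reductive elimination faster than β-hydride elimination, so the sp2–sp3 bond forms without touching the MOM acetals or the remote terminal alkene.

Step 3
Reactants: 5 1,3-bis(methoxymethoxy)-5-(non-8-en-1-yl)benzene
Product: 6 8-[3,5-bis(methoxymethoxy)phenyl]octanal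
Conditions: OsO4 (2 mol %), NaIO4 (4 equiv), 2,6-lutidine (2 equiv), 1,4-dioxane/H2O 3:1, rt
Reagents that add atoms: sodium periodate (NaIO4), [Na+].[O-]I(=O)(=O)=O
Why: Lemieux–Johnson oxidative cleavage (OsO4-catalysed dihydroxylation followed by periodate glycol cleavage, with lutidine suppressing over-oxidation) turns the terminal alkene into the aldehyde with loss of one carbon while sparing the electron-rich arene that ozone could attack.

Step 4
Reactants: 7 (S)-2-methyloxirane ((S)-propylene oxide); 8 but-3-en-1-ylmagnesium bromide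
Product: 9 (2S)-hept-6-en-2-ol
Conditions: CuI (10 mol %), THF, −30 → 0 °C; then H2O
Reagents that add atoms: none
Why: Copper-catalysed SN2 ring-opening of the terminal epoxide by the Grignard reagent occurs at the unsubstituted CH2 carbon, so the stereocentre bought with (S)-propylene oxide is not a reacting centre and is carried unchanged into the (S)-alcohol.

Step 5
Reactants: 9 (2S)-hept-6-en-2-ol
Product: 10 tert-butyl{[(2S)-hept-6-en-2-yl]oxy}dimethylsilane
Conditions: TBSCl (1.2 equiv), imidazole (2 equiv), DMF, 0 °C → rt
Reagents that add atoms: tert-butyldimethylsilyl chloride (TBSCl), CC(C)(C)[Si](C)(C)Cl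
Why: Imidazole-promoted O-silylation (Corey TBS protection) masks the secondary alcohol against the strongly basic ylide of the key step without affecting the stereocentre.

Step 6
Reactants: 10 tert-butyl{[(2S)-hept-6-en-2-yl]oxy}dimethylsilane
Product: 11 (5S)-5-[(tert-butyldimethylsilyl)oxy]hexanal
Conditions: O3, CH2Cl2, −78 °C; then PPh3 (1.2 equiv), −78 °C → rt
Reagents that add atoms: ozone, [O-][O+]=O
Why: Ozonolysis of the terminal alkene with reductive PPh3 work-up gives the aldehyde, and the silyl ether and the stereocentre (four bonds from the carbonyl, not epimerisable) are untouched.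

Step 7
Reactants: 12 propane-1,3-diylbis(triphenylphosphonium) dibromide; 6 8-[3,5-bis(methoxymethoxy)phenyl]octanal; 11 (5S)-5-[(tert-butyldimethylsilyl)oxy]hexanal
Product: 15 tert-butyl({(2S,6Z,9Z)-17-[3,5-bis(methoxymethoxy)phenyl]heptadeca-6,9-dien-2-yl}oxy)dimethylsilane, via C3 bis-ylide 13 (not isolated), via alkenyl ylide 14 (not isolated)
Conditions: 12 (2.0 equiv), NaN(SiMe3)2 (4.0 equiv), THF, −78 → 0 °C; 6 (1.0 equiv, slow addition), −78 → −20 °C; 11 (3.5 equiv), −78 °C → rt
Reagents that add atoms: none
Why: Proposed new method: a one-pot sequential double Wittig olefination of the C3 bis-ylide 13 with two different aldehydes, whose closest known relatives are the double Wittig of this same bis-ylide with two equivalents of one aldehyde (or a dialdehyde) and the sequential two-aldehyde double Wittig of the homologous (Z)-hex-3-ene-1,6-diyl bis-ylide; slow addition of limiting 6 to excess 13 at −78 °C favours mono-addition because the first oxaphosphetane hinders and deactivates the neighbouring ylide, cycloreversion on warming gives the salt-free non-stabilised ylide 14, and kinetically controlled cis-oxaphosphetane formation under lithium-free conditions sets each alkene Z while the remote (S)-centre is not involved.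

Step 8
Reactants: 15 tert-butyl({(2S,6Z,9Z)-17-[3,5-bis(methoxymethoxy)phenyl]heptadeca-6,9-dien-2-yl}oxy)dimethylsilane
Product: 16 hansfordiol D, 5-[(8Z,11Z,16S)-16-hydroxyheptadeca-8,11-dien-1-yl]benzene-1,3-diol
Conditions: HCl (1.25 M in MeOH), 45 °C
Reagents that add atoms: none
Why: Acid-catalysed methanolysis as a global deprotection transacetalises both aryl MOM ethers to dimethoxymethane and solvolyses the secondary TBS ether in the same pot, and neither the non-conjugated Z,Z-diene nor the unactivated secondary carbinol ionises or isomerises in dilute methanolic HCl, so alkene geometry and the (S)-centre are preserved.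

## Compound list

1 | 5-bromobenzene-1,3-diol (5-bromoresorcinol) | Oc1cc(O)cc(Br)c1 | starting material
2 | 1-bromo-3,5-bis(methoxymethoxy)benzene | COCOc1cc(OCOC)cc(Br)c1 | intermediate
3 | 9-bromonon-1-ene | C=CCCCCCCCBr | starting material
4 | non-8-en-1-ylmagnesium bromide | C=CCCCCCCC[Mg]Br | intermediate
5 | 1,3-bis(methoxymethoxy)-5-(non-8-en-1-yl)benzene | C=CCCCCCCCc1cc(OCOC)cc(OCOC)c1 | intermediate
6 | 8-[3,5-bis(methoxymethoxy)phenyl]octanal | O=CCCCCCCCc1cc(OCOC)cc(OCOC)c1 | intermediate
7 | (S)-2-methyloxirane ((S)-propylene oxide) | C[C@H]1CO1 | starting material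
8 | but-3-en-1-ylmagnesium bromide | C=CCC[Mg]Br | starting material
9 | (2S)-hept-6-en-2-ol | C[C@H](O)CCCC=C | intermediate
10 | tert-butyl{[(2S)-hept-6-en-2-yl]oxy}dimethylsilane | C[C@H](O[Si](C)(C)C(C)(C)C)CCCC=C | intermediate
11 | (5S)-5-[(tert-butyldimethylsilyl)oxy]hexanal | C[C@H](O[Si](C)(C)C(C)(C)C)CCCC=O | intermediate
12 | propane-1,3-diylbis(triphenylphosphonium) dibromide | [Br-].[Br-].c1ccc(cc1)[P+](CCC[P+](c1ccccc1)(c1ccccc1)c1ccccc1)(c1ccccc1)c1ccccc1 | starting material
13 | C3 bis-ylide, propane-1,3-diylidenebis(triphenyl-λ5-phosphane) | c1ccc(cc1)P(=CCC=P(c1ccccc1)(c1ccccc1)c1ccccc1)(c1ccccc1)c1ccccc1 | intermediate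
14 | alkenyl ylide, {(3Z)-11-[3,5-bis(methoxymethoxy)phenyl]undec-3-en-1-ylidene}triphenyl-λ5-phosphane | COCOc1cc(OCOC)cc(CCCCCCC/C=C\CC=P(c2ccccc2)(c2ccccc2)c2ccccc2)c1 | intermediate
15 | tert-butyl({(2S,6Z,9Z)-17-[3,5-bis(methoxymethoxy)phenyl]heptadeca-6,9-dien-2-yl}oxy)dimethylsilane | C[C@H](O[Si](C)(C)C(C)(C)C)CCC/C=C\C/C=C\CCCCCCCc1cc(OCOC)cc(OCOC)c1 | intermediate
16 | hansfordiol D, 5-[(8Z,11Z,16S)-16-hydroxyheptadeca-8,11-dien-1-yl]benzene-1,3-diol | C[C@H](O)CCC/C=C\C/C=C\CCCCCCCc1cc(O)cc(O)c1 | target

## Step count and risks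

Total step count: 8. Longest linear sequence: 5 steps (1 → 2 → 5 → 6 → 15 → 16, or equally 7 → 9 → 10 → 11 → 15 → 16).

The three steps most likely to fail are steps 7, 2 and 8.

**Step 7.** The one-pot unsymmetrical double Wittig may give mostly the two symmetrical dienes (from 6 twice or from 11 twice), or a few percent of E-isomer that is hard to remove. The fallback sets out from aldehyde 6, uses alkene 10 as partner, and comes back at 15. Aldehyde 6 is olefinated with the ylide from commercial but-3-en-1-yltriphenylphosphonium bromide (NaN(SiMe3)2, THF, −78 °C → rt) to give 1-[(8Z)-dodeca-8,11-dien-1-yl]-3,5-bis(methoxymethoxy)benzene F1. Z-selective cross-metathesis of the terminal alkene of F1 with alkene 10 (3 equiv) then gives 15 directly. The catalyst is the cyclometalated nitrato ruthenium complex Ru(NO3)(=CH–C6H4-2-OiPr)(L), where L is C,C-chelating 1-(1-adamantyl)-3-(2,6-diisopropylphenyl)imidazolin-2-ylidene (5 mol %, THF, 35 °C, static vacuum to remove ethylene). The route resumes with step 8.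

**Step 2.** The Kumada–Corriu coupling may suffer from reduction or homocoupling of the Grignard reagent. The fallback sets out from bromide 2 and comes back at aldehyde 6, so it also bypasses step 3. Commercial oct-7-en-1-ol is hydroborated with 9-BBN (2.2 equiv, THF, 0 °C → rt; any O–B bond from the excess reagent is hydrolysed by the aqueous base) to give 8-(9-borabicyclo[3.3.1]nonan-9-yl)octan-1-ol F2 in the flask. B-alkyl Suzuki–Miyaura coupling of F2 with 2 (PdCl2(dppf) 3 mol %, aq. K3PO4, THF/DMF, 60 °C) gives 8-[3,5-bis(methoxymethoxy)phenyl]octan-1-ol F3. Dess–Martin periodinane (NaHCO3, CH2Cl2, 0 °C → rt) oxidises F3 to 6.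

**Step 8.** During acidic methanolysis the formaldehyde equivalent set free next to the very nucleophilic resorcinol could re-alkylate the ring, or MOM cleavage could stall. The fallback sets out from 15 and comes back at 16 by a staged, aprotic deprotection. Bu4NF (THF, 0 °C → rt) removes only the silyl ether to give (2S,6Z,9Z)-17-[3,5-bis(methoxymethoxy)phenyl]heptadeca-6,9-dien-2-ol F4. The two MOM ethers of F4 are then cleaved with ZnBr2 and propane-1-thiol (CH2Cl2, 0 °C, minutes). In this Lewis-acid, soft-nucleophile cleavage the methoxymethyl unit is trapped on sulfur and never becomes a free electrophile, giving 16.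

## Further compounds

F1 | step 7 | 1-[(8Z)-dodeca-8,11-dien-1-yl]-3,5-bis(methoxymethoxy)benzene | C=CC/C=C\CCCCCCCc1cc(OCOC)cc(OCOC)c1
F2 | step 2 | 8-(9-borabicyclo[3.3.1]nonan-9-yl)octan-1-ol | OCCCCCCCCB1C2CCCC1CCC2
F3 | step 2 | 8-[3,5-bis(methoxymethoxy)phenyl]octan-1-ol | OCCCCCCCCc1cc(OCOC)cc(OCOC)c1
F4 | step 8 | (2S,6Z,9Z)-17-[3,5-bis(methoxymethoxy)phenyl]heptadeca-6,9-dien-2-ol | C[C@H](O)CCC/C=C\C/C=C\CCCCCCCc1cc(OCOC)cc(OCOC)c1
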